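Retrosynthesis: the C3=C4 double bond of ring B is traced back to a racemic 3,4-dihydrocoumarin, with the C8 hydroxyl acetylated only for that oxidation. C4–C4a and C8a–O1 are then cut together and C4 is returned to C8a, which reveals a 3,3-diarylpropanoic acid with a free phenol. That acid is cut at C4–C1' (ring C), at C3=C4 (ylide) and at the formyl carbon on ring A.
Enabling feature: in ring A the carbons C8 (free OH), C8a (bond to O1) and C4a (bond to C4) are contiguous, and the C5 and C7 methoxy groups stand ortho and para to C4a. An oxidised C8 phenol can therefore accept the carboxyl oxygen at C8a and then pass C4 on to C4a.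
Forward order: ring A is bought, and a provisional pyranone ring (6,8-dimethoxy series) is closed by formylation and Wittig lactonisation. Ring C is joined at C4 by rhodium catalysis and the lactone is opened. A spiro γ-lactone then closes on the ipso carbon and expands to ring B of the 8-hydroxy-5,7-dimethoxy series, and dehydrogenation gives the coumarin.
Stereochemistry: the target has no stereocentre. C4 is racemic from the conjugate addition, the spiro centre is transient, and both are gone before the last step.

Key step: step 5

Remark: ring A atoms of the intermediates in the key step are named with the coumarin numbering of the target, every compound with a C4 stereocentre is a racemate, and the three starting materials are taken to be commercial.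

Step 1
Reactants: 1 2,4-dimethoxyphenol
Product: 3 2-hydroxy-3,5-dimethoxybenzaldehyde, via 2-(hydroxymethyl)-4,6-dimethoxyphenol 2 (not isolated)
Conditions: MgCl2, Et3N, (CH2O)n, MeCN, reflux; then 1 M HCl
Reagents that add atoms: paraformaldehyde (reacts as formaldehyde), C=O
Why: Casnati–Skattebøl ortho-formylation, in which the magnesium phenoxide of 1 directs formaldehyde to the only free ortho carbon (the para carbon carries a methoxy group) to give the magnesium salt of 2, and a second formaldehyde accepts hydride from its benzylic alkoxide in an Oppenauer-type transfer to deliver aldehyde 3.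

Step 2
Reactants: 3 2-hydroxy-3,5-dimethoxybenzaldehyde; 4 ethyl (triphenylphosphoranylidene)acetate
Product: 6 6,8-dimethoxy-2H-chromen-2-one (6,8-dimethoxycoumarin), via ethyl 3-(2-hydroxy-3,5-dimethoxyphenyl)acrylate 5 (not isolated)
Conditions: PhNEt2, reflux, N2
Reagents that add atoms: none
Why: Wittig olefination with a stabilised ylide followed by thermal lactonisation, the standard one-pot passage from salicylaldehydes to coumarins, in which the E and Z isomers of 5 equilibrate at the reflux temperature and the Z isomer is drained by attack of the phenol on the ester with loss of ethanol.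

Step 3
Reactants: 6 6,8-dimethoxy-2H-chromen-2-one; 7 3,4-dimethoxyphenylboronic acid
Product: 8 rac-4-(3,4-dimethoxyphenyl)-6,8-dimethoxy-3,4-dihydro-2H-chromen-2-one
Conditions: [RhCl(cod)]2 (3 mol %), KOH (15 mol %), 7 (3 equiv), dioxane–H2O (10:1), 60 °C; dilute HCl work-up
Reagents that add atoms: none
Why: Hayashi–Miyaura 1,4-addition, known for coumarins, in which the aryl–rhodium species formed by transmetallation from 7 inserts the C3=C4 bond with aryl delivery to C4, water releases the product from the oxa-π-allyl rhodium, the two methoxy groups are meta to C4a and so do not deactivate the acceptor, and the achiral diene ligand leaves the new C4 stereocentre racemic.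

Step 4
Reactants: 8 rac-4-(3,4-dimethoxyphenyl)-6,8-dimethoxy-3,4-dihydro-2H-chromen-2-one
Product: 9 rac-3-(3,4-dimethoxyphenyl)-3-(2-hydroxy-3,5-dimethoxyphenyl)propanoic acid
Conditions: LiOH (3 equiv), degassed THF–H2O, 0 °C → rt; 1 M HCl to pH 3–4 at 0 °C, EtOAc extraction, concentration below 25 °C, used at once
Reagents that add atoms: lithium hydroxide, [Li+].[OH-]
Why: Saponification of a phenolic lactone is fast because phenoxide is a good leaving group, oxygen-free base protects the electron-rich phenoxide, and cold acidification without heat or strong acid keeps 9 from closing back to 8 while C4 is untouched.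

Step 5
Reactants: 9 rac-3-(3,4-dimethoxyphenyl)-3-(2-hydroxy-3,5-dimethoxyphenyl)propanoic acid
Product: 11 rac-4-(3,4-dimethoxyphenyl)-8-hydroxy-5,7-dimethoxy-3,4-dihydro-2H-chromen-2-one, via spirolactone dienone 10 (not isolated)
Conditions: PhI(OAc)2 (1.0 equiv), (CF3)2CHOH, 4 Å MS, 0 °C; evaporate cold; then BF3·OEt2 (0.3 equiv), CH2Cl2, −40 → 0 °C
Reagents that add atoms: none
Why: Proposed new method: the phenol oxygen (future C8–OH) exchanges onto trivalent iodine, departure of PhI makes the ortho and para carbons of ring A electrophilic, and in the poorly nucleophilic solvent the tethered carboxyl group, which can reach only the side-chain-bearing ortho carbon (future C8a), closes the γ-lactone there 5-exo-trig to give the cyclohexa-2,4-dienone 10. BF3 on the dienone carbonyl turns 10 into an arenium ion with its charge on C8, C6 and C4a, none of which carries a methoxy group; a 1,2-shift of the benzylic carbon C4 from C8a to C4a moves the charge to C8a, C7 and C5, where O1 and both methoxy groups stabilise it, and loss of the C4a proton rearomatises ring A, so ring B arises by expansion of the five-membered spirolactone to six members and not by a new cyclisation. The closest known reaction types are the oxidative ortho-spirolactonisation of 3-(2-hydroxyaryl)propanoic acids with trivalent iodine reagents and the acid dienone–phenol rearrangement of para-spirolactone dienones to 6-hydroxydihydrocoumarins; their combination on an ortho dienone, with transposition of the lactone, has not been shown. The step needs carbon and not oxygen to migrate, and only to C4a: the γ-lactone is locked as an E-ester whose carbonyl oxygen points away from C4a and cannot form the bridged acyloxonium ion that carries oxygen shifts in acyclic quinol acetates, the three-atom tether excludes longer shifts, a shift to the carbonyl carbon C8 is a reversible dead end with no proton to lose, and the veratryl-substituted C4 is an excellent migrating group that, even if it departs as a tethered benzylic cation, is recaptured at the same C4a. One equivalent of oxidant and removal of solvent and acetic acid before the Lewis acid is added keep the new, easily oxidised phenol 11 and the electron-rich ring C away from active iodane. The spiro carbon of 10 arises without control as a mixture of diastereomers and becomes planar again in the shift, and C4 stays racemic, so 11 holds no new stereocentre.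

Step 6
Reactants: 11 rac-4-(3,4-dimethoxyphenyl)-8-hydroxy-5,7-dimethoxy-3,4-dihydro-2H-chromen-2-one
Product: 12 rac-4-(3,4-dimethoxyphenyl)-5,7-dimethoxy-2-oxo-3,4-dihydro-2H-chromen-8-yl acetate
Conditions: Ac2O, DMAP (cat.), pyridine, 0 °C → rt
Reagents that add atoms: acetic anhydride, CC(=O)OC(C)=O
Why: Standard O-acetylation of a phenol under nucleophilic catalysis masks the oxidation-prone 4-methoxyphenol unit of ring A before a quinone oxidant is used and leaves the lactone untouched.

Step 7
Reactants: 12 rac-4-(3,4-dimethoxyphenyl)-5,7-dimethoxy-2-oxo-3,4-dihydro-2H-chromen-8-yl acetate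
Product: 13 4-(3,4-dimethoxyphenyl)-5,7-dimethoxy-2-oxo-2H-chromen-8-yl acetate
Conditions: DDQ (2 equiv), 1,4-dioxane, reflux
Reagents that add atoms: none
Why: DDQ dehydrogenation is the usual way from 4-aryl-3,4-dihydrocoumarins to 4-arylcoumarins, since hydride leaves the doubly benzylic C4, where the cation is stabilised by the C5 and C7 methoxy groups and by ring C, and loss of a C3 proton gives the conjugated pyranone and removes the only stereocentre.

Step 8
Reactants: 13 4-(3,4-dimethoxyphenyl)-5,7-dimethoxy-2-oxo-2H-chromen-8-yl acetate
Product: 14 4-(3,4-dimethoxyphenyl)-8-hydroxy-5,7-dimethoxy-2H-chromen-2-one (8-hydroxy-5,7,3',4'-tetramethoxy-4-phenylcoumarin)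
Conditions: K2CO3 (0.2 equiv), MeOH–CH2Cl2, 0 °C → rt; then dilute HCl
Reagents that add atoms: none
Why: Base-catalysed (Zemplén-type) transesterification cleaves the activated aryl acetate far faster than methoxide affects the conjugated coumarin lactone, and any opened Z-cinnamate closes again on acidification.

Compound list
1 | 2,4-dimethoxyphenol | COc1ccc(O)c(OC)c1 | starting material
2 | 2-(hydroxymethyl)-4,6-dimethoxyphenol (present as its magnesium salt, not isolated) | COc1cc(CO)c(O)c(OC)c1 | intermediate
3 | 2-hydroxy-3,5-dimethoxybenzaldehyde | COc1cc(OC)c(O)c(C=O)c1 | intermediate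
4 | ethyl (triphenylphosphoranylidene)acetate | CCOC(=O)C=P(c1ccccc1)(c1ccccc1)c1ccccc1 | starting material
5 | ethyl 3-(2-hydroxy-3,5-dimethoxyphenyl)acrylate (E/Z mixture, not isolated) | CCOC(=O)C=Cc1cc(OC)cc(OC)c1O | intermediate
6 | 6,8-dimethoxy-2H-chromen-2-one | COc1cc(OC)c2oc(=O)ccc2c1 | intermediate
7 | 3,4-dimethoxyphenylboronic acid | COc1ccc(B(O)O)cc1OC | starting material
8 | rac-4-(3,4-dimethoxyphenyl)-6,8-dimethoxy-3,4-dihydro-2H-chromen-2-one | COc1ccc(C2CC(=O)Oc3c(OC)cc(OC)cc32)cc1OC | intermediate
9 | rac-3-(3,4-dimethoxyphenyl)-3-(2-hydroxy-3,5-dimethoxyphenyl)propanoic acid | OC(=O)CC(c1ccc(OC)c(OC)c1)c1cc(OC)cc(OC)c1O | intermediate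
10 | 4-(3,4-dimethoxyphenyl)-7,9-dimethoxy-1-oxaspiro[4.5]deca-7,9-diene-2,6-dione (racemic, both diastereomers at the spiro carbon, not isolated) | O=C1CC(c2ccc(OC)c(OC)c2)C2(O1)C=C(OC)C=C(OC)C2=O | intermediate
11 | rac-4-(3,4-dimethoxyphenyl)-8-hydroxy-5,7-dimethoxy-3,4-dihydro-2H-chromen-2-one | COc1ccc(C2CC(=O)Oc3c(O)c(OC)cc(OC)c32)cc1OC | intermediate
12 | rac-4-(3,4-dimethoxyphenyl)-5,7-dimethoxy-2-oxo-3,4-dihydro-2H-chromen-8-yl acetate | COc1ccc(C2CC(=O)Oc3c(OC(C)=O)c(OC)cc(OC)c32)cc1OC | intermediate
13 | 4-(3,4-dimethoxyphenyl)-5,7-dimethoxy-2-oxo-2H-chromen-8-yl acetate | COc1ccc(-c2cc(=O)oc3c(OC(C)=O)c(OC)cc(OC)c23)cc1OC | intermediate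
14 | 4-(3,4-dimethoxyphenyl)-8-hydroxy-5,7-dimethoxy-2H-chromen-2-one | COc1ccc(-c2cc(=O)oc3c(O)c(OC)cc(OC)c23)cc1OC | target

Total step count: 8. Longest linear sequence: 8 (1 → 3 → 6 → 8 → 9 → 11 → 12 → 13 → 14).

Steps most likely to fail

Step 5 (proposed new method). Several processes could divert the cascade:
- The oxidised phenol may be captured at the methoxy-bearing para carbon by acetate, solvent or traces of water, with later loss of methanol.
- The oxidised phenol may lose the benzylic C4 proton (quinone methide formation).
- Acid 9 may reclose under acid catalysis before it is oxidised.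
- The 2,4-dienone may dimerise by Diels–Alder reaction.
- Ring C may capture the activated dienone in a Friedel–Crafts sense instead of the shift taking place.

The fallback uses known chemistry and sets out from 3. A Dakin oxidation (H2O2, aqueous NaOH, 0 °C → rt) exchanges the formyl group for a hydroxyl and should give 3,5-dimethoxybenzene-1,2-diol F1. This is condensed with commercial (E)-3,4-dimethoxycinnamic acid in CF3CO2H at reflux, an acid-mediated hydroarylation–lactonisation. Alkylation at the ring carbon next to one hydroxyl and ortho/para to the methoxy groups, followed by lactone closure, rejoins the route at 11.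

Step 3. Insertion of the aryl–rhodium species into the coumarin may be slow. The electron-rich boronic acid may then undergo protodeboronation, or the aqueous base may open the lactone and withdraw the acceptor. The fallback sets out from 6 and 7. An oxidative Heck arylation (Pd(OAc)2, 1,10-phenanthroline, O2, DMF, 80 °C), known for coumarins and arylboronic acids, should give 4-(3,4-dimethoxyphenyl)-6,8-dimethoxy-2H-chromen-2-one F2. Hydrogenation of its C3=C4 bond (H2, Pd/C, AcOH–EtOAc) comes back to the route at 8.

Step 7. Hydride abstraction may stall because C4–H is shielded by the C5 methoxy group and ring C, and long heating with excess quinone may degrade or couple the electron-rich rings. The fallback replaces hydride abstraction by enolate chemistry and sets out from 11.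
- Silylation (TBSCl, imidazole, DMF) gives rac-8-(tert-butyldimethylsilyloxy)-4-(3,4-dimethoxyphenyl)-5,7-dimethoxy-3,4-dihydro-2H-chromen-2-one F3.
- Enolisation and selenenylation anti to the C4 aryl group (LiHMDS, THF, −78 °C; PhSeCl) give the trans-3-(phenylselanyl) lactone F4.
- H2O2 in CH2Cl2 at 0 °C forms the selenoxide F5. Its selenium is cis to C4–H, so syn elimination should give 8-(tert-butyldimethylsilyloxy)-4-(3,4-dimethoxyphenyl)-5,7-dimethoxy-2H-chromen-2-one F6.
- Desilylation (Bu4NF, AcOH, THF) comes back to the route at 14.

Further compounds
F1 | step 5 | 3,5-dimethoxybenzene-1,2-diol | COc1cc(O)c(O)c(OC)c1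
F2 | step 3 | 4-(3,4-dimethoxyphenyl)-6,8-dimethoxy-2H-chromen-2-one | COc1ccc(-c2cc(=O)oc3c(OC)cc(OC)cc23)cc1OC
F3 | step 7 | rac-8-(tert-butyldimethylsilyloxy)-4-(3,4-dimethoxyphenyl)-5,7-dimethoxy-3,4-dihydro-2H-chromen-2-one | COc1ccc(C2CC(=O)Oc3c(O[Si](C)(C)C(C)(C)C)c(OC)cc(OC)c32)cc1OC
F4 | step 7 | rac-trans-8-(tert-butyldimethylsilyloxy)-4-(3,4-dimethoxyphenyl)-5,7-dimethoxy-3-(phenylselanyl)-3,4-dihydro-2H-chromen-2-one (one enantiomer drawn) | COc1ccc([C@@H]2[C@@H]([Se]c3ccccc3)C(=O)Oc3c(O[Si](C)(C)C(C)(C)C)c(OC)cc(OC)c32)cc1OC
F5 | step 7 | rac-trans-8-(tert-butyldimethylsilyloxy)-4-(3,4-dimethoxyphenyl)-5,7-dimethoxy-3-(phenylseleninyl)-3,4-dihydro-2H-chromen-2-one (mixture at selenium, one enantiomer drawn) | COc1ccc([C@@H]2[C@@H]([Se](=O)c3ccccc3)C(=O)Oc3c(O[Si](C)(C)C(C)(C)C)c(OC)cc(OC)c32)cc1OC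
F6 | step 7 | 8-(tert-butyldimethylsilyloxy)-4-(3,4-dimethoxyphenyl)-5,7-dimethoxy-2H-chromen-2-one | COc1ccc(-c2cc(=O)oc3c(O[Si](C)(C)C(C)(C)C)c(OC)cc(OC)c23)cc1OC
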